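- The north run was the flask I had to call before it ran, with cJ cut to 90.0 mM against 120 mM of X, so the charge held J below X.

| setting | east | west | south-east | south | north |
|---|---|---|---|---|---|
| X | 120 mM | 120 mM | 120 mM | 60.0 mM | 120 mM |
| J | 360 mM | 360 mM | 360 mM | 360 mM | 90.0 mM |
| Z | 6.00 mM | 6.00 mM | 9.00 mM | 6.00 mM | 6.00 mM |
| Q |  | 36.0 mM |  |  |  |
| time |  |  |  |  | 86 s |

| east run: time / s | east run: [Q] / mM | west run: time / s | west run: [Q] / mM | south-east run: time / s | south-east run: [Q] / mM | south run: time / s | south run: [Q] / mM |
|---|---|---|---|---|---|---|---|
| 14 | 23.7 | 14 | 59.7 | 14 | 33.3 | 14 | 11.4 |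
| 29 | 42.4 | 29 | 78.2 | 29 | 57.5 | 29 | 21.5 |
| 43 | 56.4 | 43 | 94.0 | 43 | 72.0 | 43 | 29.1 |
| 57 | 68.3 | 57 | 104.9 | 57 | 83.6 | 57 | 35.6 |
| 72 | 77.7 | 72 | 112.4 | 72 | 92.5 | 72 | 39.9 |
| 86 | 83.0 | 86 | 119.2 | 86 | 98.3 | 86 | 44.0 |

(each reading ± 0.6 mM)

- order of the initial rate in [Z], near the charge of the east run, the rate being that where two percent of its X are Q
- order of the initial rate in [X], near the charge of the east run, the rate being that where two percent of its X are Q (one fixed amount of Q, the same in the runs compared)
- Q in the north run at 86 s, as a share of the X charged

- Overall: X + J -> Q, with Z as catalyst.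
- Constant volume, constant temperature.
- An order is taken over about fifteen percent of the charge, up and down.

- I read the start from the east run. Its first reading gave a mean rate of 1.69 mM/s, and dividing that by cX·cJ at the midpoint of the interval gave 4.50 × 10⁻⁵ /mM/s, my pair constant, the rate of making Q per unit of cX·cJ at 6.00 mM of Z, an apparent second-order rate constant.
- By its first reading the west run had made 23.7 mM beyond its added Q, and the east run 23.7 mM, so I gave Q no part in the rate.
- The south run, with half the X, made about half as much by that reading, which fitted the first power of cX.
- The earlier runs held J at 360 mM, so the first power of cJ was my assumption.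
- With that constant, the north run started at 0.486 mM/s. Unslowed, this rate came to 41.8 mM by 86 s.
- I tried an end rate of half the start rate, and took the mean rate as the start rate times the square root of that factor. That gave 29.5 mM.
- At that amount in the north run, the factor from X was 0.754 and the factor from J 0.672, so the factor from J stood lower than the factor from X. J was the limiting reagent there, whereas in the east run the same amount left J's factor at 0.918, above X's.
- Together the factors came to 0.507, which closed my trial of half.
- My call was 24.6 % of the X charged, slightly lower than the forecast's figure.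
- The forecast gave 24.7 %, with orders of 1 in Z and 1 in X, and warned: “This extrapolates to low J, outside the range tested”.
- The north run gave 24.9 %, with orders of 0.97 in Z and 1.0 in X, and each forecast value stood within its margin.

    Z + X + J → Q + Z (7.360 /M²/s)
    X + J → Q (0.01550 /M/s)
    Z + Yx → Gu

- In the south run, 4.50 × 10⁻⁵ /mM/s gave 0.926 mM/s once 2.40 mM of Q had been made, beside the flask's 0.93 mM/s. Taking 0.0155 /M/s out of 4.50 × 10⁻⁵ /mM/s left the north run a start rate of 0.318 mM/s, and without the uncatalysed conversion of X and J that run ended at 18.2 %.

All runs come from a simulation for an exercise, and the scatter is random.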